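The route rests on taking the α-methylene-γ-butyrolactone (ring O–C6–C7–C11–C12) apart into carbon dioxide and an open C6–C7–C11 chain. The key step exploits the 1,3-relationship of C6 and C11 across C7: C11 is nucleophilic (1,1-disubstituted alkenylboronate), C6 electrophilic (secondary mesylate of inverted configuration). One copper-catalysed operation carboxylates C11 and lets the new carboxylate displace the mesylate, which forms C11–C12 and O–C6 and sets C6 by inversion. The acyclic precursor arises from an allene diboration/allylboration that unites both halves and sets C6 and C7. Ring-closing metathesis at C1=C10 then closes the ten-membered ring, and O8 acylation and desilylation finish.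

Key step: step 14

Remark: germacrane numbering is used (C1–C10 ring, C11–C13 lactone side chain, C14 on C10, C15 on C4). The C1=C10 alkene of the target is E by the sequence rule, but C2 and C9 are cis on the ring.
Abbreviations: TBS = tert-butyldimethylsilyl, TES = triethylsilyl, Bpin = 4,4,5,5-tetramethyl-1,3,2-dioxaborolan-2-yl, IPr = 1,3-bis(2,6-diisopropylphenyl)imidazol-2-ylidene, (R)-TRIP = (R)-3,3'-bis(2,4,6-triisopropylphenyl)-1,1'-binaphthyl-2,2'-diyl hydrogen phosphate.

Step 1
Reactants: 1 (4R)-4-benzyl-1,3-oxazolidin-2-one; 2 hex-5-enoyl chloride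
Product: 3 (4R)-4-benzyl-3-(hex-5-enoyl)-1,3-oxazolidin-2-one
Conditions: n-BuLi, THF, −78 °C; then 2, −78 → 0 °C
Reagents that add atoms: none
Why: N-acylation of the lithiated oxazolidinone with an acid chloride is a routine imide formation and creates no stereocentre.

Step 2
Reactants: 3 imide; 4 tert-butyl bromoacetate
Product: 5 tert-butyl (3S)-3-{[(4R)-4-benzyl-2-oxo-1,3-oxazolidin-3-yl]carbonyl}hept-6-enoate
Conditions: NaN(SiMe3)2, THF, −78 °C; then 4, −78 → −40 °C
Reagents that add atoms: none
Why: Evans asymmetric alkylation, in which the chelated Z-sodium enolate is attacked on the face opposite the benzyl group, sets C4 as S.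

Step 3
Reactants: 5 alkylated imide
Product: 6 tert-butyl (3S)-3-(hydroxymethyl)hept-6-enoate
Conditions: LiBH4, MeOH (1 equiv), Et2O, 0 °C
Reagents that add atoms: none
Why: Reductive removal of the auxiliary works because the activated exocyclic imide carbonyl is reduced much faster than the hindered tert-butyl ester, and C4 is not touched.

Step 4
Reactants: 6 hydroxy ester
Product: 7 tert-butyl (3S)-3-{[(tert-butyldimethylsilyl)oxy]methyl}hept-6-enoate
Conditions: TBSCl, imidazole, CH2Cl2, rt
Reagents that add atoms: tert-butyldimethylsilyl chloride CC(C)(C)[Si](C)(C)Cl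
Why: Imidazole-promoted silylation of the primary alcohol masks O15 before lactonisation onto the ester can set in.

Step 5
Reactants: 7 silyl ether ester
Product: 8 (3S)-3-{[(tert-butyldimethylsilyl)oxy]methyl}hept-6-enal (C1–C6 and C15)
Conditions: i-Bu2AlH (1.1 equiv), CH2Cl2, −78 °C; aq. potassium sodium tartrate
Reagents that add atoms: none
Why: Partial ester reduction stops at the aldehyde because the aluminium hemiacetal of the bulky ester is stable at −78 °C and collapses only on work-up.

Step 6
Reactants: 9 2-methylidenepropane-1,3-diol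
Product: 10 2-{[(tert-butyldimethylsilyl)oxy]methyl}prop-2-en-1-ol
Conditions: NaH (1.0 equiv), THF, 0 °C → rt; then TBSCl
Reagents that add atoms: tert-butyldimethylsilyl chloride CC(C)(C)[Si](C)(C)Cl
Why: Monosilylation through the sparingly soluble monosodium alkoxide differentiates the two equivalent hydroxyl groups.

Step 7
Reactants: 10 monosilyl ether
Product: 11 2-{[(tert-butyldimethylsilyl)oxy]methyl}prop-2-en-1-yl acetate
Conditions: Ac2O, pyridine, DMAP (cat.), CH2Cl2, 0 °C → rt
Reagents that add atoms: acetic anhydride CC(=O)OC(C)=O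
Why: Routine acetylation turns the free allylic alcohol into a leaving group for palladium.

Step 8
Reactants: 11 allylic acetate
Product: 12 pinacol 2-{[(tert-butyldimethylsilyl)oxy]methyl}allylboronate
Conditions: B2pin2, Pd(dba)2 (5 mol %), DMSO, 50 °C
Reagents that add atoms: bis(pinacolato)diboron CC1(C)OB(OC1(C)C)B1OC(C)(C)C(C)(C)O1
Why: In this Miyaura-type allylic borylation zerovalent palladium ionises the acetate to a 2-substituted π-allyl complex with two equivalent termini, so borylation poses no regiochemical question.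

Step 9
Reactants: 12 allylboronate; 13 3-(trimethylsilyl)prop-2-ynal
Product: 15 (3R)-5-{[(tert-butyldimethylsilyl)oxy]methyl}hex-5-en-1-yn-3-ol, via O-boryl adduct 14 (not isolated)
Conditions: (R)-TRIP (5 mol %), 4 Å molecular sieves, toluene, −30 °C; then K2CO3, MeOH, rt
Reagents that add atoms: none
Why: Chiral-phosphoric-acid-catalysed allylboration runs through a closed six-membered transition state in which (R)-TRIP directs the allyl group to the Re face of the ynal and sets C8 as R, and methanolysis of the borate and base-catalysed protodesilylation of the alkyne follow in the same flask.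

Step 10
Reactants: 15 propargylic alcohol; 16 paraformaldehyde (formaldehyde source)
Product: 18 (4R)-6-{[(tert-butyldimethylsilyl)oxy]methyl}hepta-1,2,6-trien-4-ol, via propargylic amine 17 (not isolated)
Conditions: CuI (0.5 equiv), Cy2NH, 1,4-dioxane, reflux
Reagents that add atoms: none
Why: In this Crabbé homologation the copper acetylide, formaldehyde and dicyclohexylamine give Mannich base 17, and a copper-assisted 1,5-hydride shift then expels the imine to leave the terminal allene (C7=C11=C13) with C8 untouched.

Step 11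
Reactants: 18 α-allenol
Product: 19 (4R)-6-{[(tert-butyldimethylsilyl)oxy]methyl}-4-[(triethylsilyl)oxy]hepta-1,2,6-triene
Conditions: TESCl, imidazole, CH2Cl2, 0 °C
Reagents that add atoms: triethylsilyl chloride CC[Si](Cl)(CC)CC
Why: Silylation masks O8 with a group that can later be removed in the presence of the two primary TBS ethers.

Step 12
Reactants: 19 allene; 8 aldehyde
Product: 22 open-chain (4S,6S,7S,8R)-alkenylboronate alcohol (6-OH; C7 bears 1-(Bpin)ethenyl; 8-OTES; 14- and 15-OTBS; terminal alkenes at C1 and C10), via Z-diboronate 20 (not isolated), via O-boryl adduct 21 (not isolated)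
Conditions: B2pin2, Pd(dba)2 (5 mol %), 3-iodo-2-methylcyclohex-2-en-1-one (10 mol %), toluene, 80 °C; filtration through Celite; then 8, (R)-TRIP (10 mol %), 4 Å molecular sieves, toluene, 0 °C → rt; aq. NaHCO3
Reagents that add atoms: bis(pinacolato)diboron CC1(C)OB(OC1(C)C)B1OC(C)(C)C(C)(C)O1
Why: Palladium-catalysed allene diboration adds B2pin2 across the terminal C11=C13 bond on the side away from C8 and gives Z-allylboronate 20, whose phosphoric-acid-catalysed allylboration of 8 passes through a closed chair in which the Z geometry makes O6 and C8 syn along the C5–C6–C7–C11 chain, (R)-TRIP selects the Re face of the aldehyde (6S), and the allylic 1,3-strain conformer at C8 (H8 in the alkene plane, C8–C9 anti to the forming bond) should expose the same C7 face, so that the C7 alkenyl group ends up anti to both O6 and O8.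

Step 13
Reactants: 22 alcohol
Product: 23 open-chain (4S,6S,7R,8R)-alkenylboronate mesylate (as 22, 6-OMs)
Conditions: MsCl, Et3N, CH2Cl2, 0 °C
Reagents that add atoms: methanesulfonyl chloride CS(=O)(=O)Cl
Why: Mesylation takes place at oxygen, so the C6 configuration is retained (the C7 descriptor changes only through priorities) and the alkenylboronate is inert.

Step 14
Reactants: 23 mesylate; 24 carbon dioxide
Product: 26 open-chain (4S,6R,7S,8R)-α-methylene-γ-butyrolactone (trans-6,7-disubstituted; 8-OTES; 14- and 15-OTBS), via potassium carboxylate 25 (not isolated)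
Conditions: (IPr)CuCl (10 mol %), KOtBu (1.1 equiv), CO2 (1 atm), THF/DMF, 70 °C
Reagents that add atoms: none
Why: KOtBu turns (IPr)CuCl into (IPr)CuOtBu, which takes the C11 alkenyl group from boron by transmetalation; the alkenylcopper inserts CO2 into its Cu–C bond (new C11–C12 bond), and salt exchange releases potassium carboxylate 25 and tBuOBpin while copper re-enters the cycle. On continued heating a carboxylate oxygen of 25 displaces the C6 mesylate from the rear (new O–C6 bond), so both lactone bonds arise in one flask from one molecule of CO2. The closest known reaction types are the copper–carbene-catalysed carboxylation of aryl- and alkenylboronic esters with CO2 and the invertive lactonisation of γ-sulfonyloxy carboxylates. The only ring closed is the five-membered lactone, by a 5-exo-tet substitution. C6 is the only stereocentre that changes: inversion turns 6S into 6R and places H6 and H7 trans, while C4, C7 and C8 are spectators. Carboxylation must outrun base-induced elimination, which is favoured because tert-butoxide is tied up as borate and as tert-butyl carbonate under CO2, and substitution must occur only at C6, which carries the only leaving group at γ-lactone distance while O8 is masked as a silyl ether.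

Step 15
Reactants: 26 diene lactone
Product: 27 (1(10)E,4S,6R,7S,8R)-8-(triethylsilyloxy)-14,15-bis(tert-butyldimethylsilyloxy)germacra-1(10),11(13)-dien-12,6-olide
Conditions: second-generation Hoveyda–Grubbs catalyst (15 mol %), toluene (1 mM), 100 °C, argon sparge
Reagents that add atoms: none
Why: Ring-closing metathesis should initiate at the monosubstituted C1 alkene and close onto the 1,1-disubstituted C10 alkene, with the ring-cis trisubstituted alkene being the less strained geometry of a cyclodecene and the electron-poor α-methylene lactone the slower partner.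

Step 16
Reactants: 27 macrocyclic TES ether
Product: 28 (1(10)E,4S,6R,7R,8R)-8-hydroxy-14,15-bis(tert-butyldimethylsilyloxy)germacra-1(10),11(13)-dien-12,6-olide
Conditions: PPTS (cat.), MeOH/CH2Cl2, 0 °C
Reagents that add atoms: none
Why: Mild acid methanolysis cleaves the far more labile TES ether selectively beside the two primary TBS ethers and changes no stereocentre (the C7 descriptor changes only through priorities).

Step 17
Reactants: 28 C8 alcohol; 29 methacrylic anhydride
Product: 30 (1(10)E,4S,6R,7S,8R)-8-(methacryloyloxy)-14,15-bis(tert-butyldimethylsilyloxy)germacra-1(10),11(13)-dien-12,6-olide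
Conditions: Et3N, DMAP (cat.), CH2Cl2, 0 °C → rt
Reagents that add atoms: none
Why: DMAP-catalysed acylation of the only free hydroxyl group installs the ester at oxygen with retention at C8.

Step 18
Reactants: 30 bis-silyl ether
Product: 31 target, (1(10)E,4S,6R,7S,8R)-14,15-dihydroxy-8-(methacryloyloxy)germacra-1(10),11(13)-dien-12,6-olide
Conditions: HF·pyridine, pyridine, THF, 0 °C → rt
Reagents that add atoms: none
Why: Buffered fluoride desilylation removes both primary TBS groups under non-basic conditions that the methacrylate and the α-methylene lactone tolerate.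

Compound list
1 | (4R)-4-benzyl-1,3-oxazolidin-2-one | O=C1N[C@H](Cc2ccccc2)CO1 | starting material
2 | hex-5-enoyl chloride | C=CCCCC(=O)Cl | starting material
3 | (4R)-4-benzyl-3-(hex-5-enoyl)-1,3-oxazolidin-2-one | C=CCCCC(=O)N1[C@H](Cc2ccccc2)COC1=O | intermediate
4 | tert-butyl bromoacetate | CC(C)(C)OC(=O)CBr | starting material
5 | tert-butyl (3S)-3-{[(4R)-4-benzyl-2-oxo-1,3-oxazolidin-3-yl]carbonyl}hept-6-enoate | C=CCC[C@@H](CC(=O)OC(C)(C)C)C(=O)N1[C@H](Cc2ccccc2)COC1=O | intermediate
6 | tert-butyl (3S)-3-(hydroxymethyl)hept-6-enoate | C=CCC[C@H](CO)CC(=O)OC(C)(C)C | intermediate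
7 | tert-butyl (3S)-3-{[(tert-butyldimethylsilyl)oxy]methyl}hept-6-enoate | C=CCC[C@H](CO[Si](C)(C)C(C)(C)C)CC(=O)OC(C)(C)C | intermediate
8 | (3S)-3-{[(tert-butyldimethylsilyl)oxy]methyl}hept-6-enal | C=CCC[C@H](CO[Si](C)(C)C(C)(C)C)CC=O | intermediate
9 | 2-methylidenepropane-1,3-diol | C=C(CO)CO | starting material
10 | 2-{[(tert-butyldimethylsilyl)oxy]methyl}prop-2-en-1-ol | C=C(CO)CO[Si](C)(C)C(C)(C)C | intermediate
11 | 2-{[(tert-butyldimethylsilyl)oxy]methyl}prop-2-en-1-yl acetate | CC(=O)OCC(=C)CO[Si](C)(C)C(C)(C)C | intermediate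
12 | pinacol 2-{[(tert-butyldimethylsilyl)oxy]methyl}allylboronate | C=C(CB1OC(C)(C)C(C)(C)O1)CO[Si](C)(C)C(C)(C)C | intermediate
13 | 3-(trimethylsilyl)prop-2-ynal | C[Si](C)(C)C#CC=O | starting material
14 | O-Bpin borate of (3R)-5-(TBSO-methyl)-1-(trimethylsilyl)hex-5-en-1-yn-3-ol | C[Si](C)(C)C#C[C@H](OB1OC(C)(C)C(C)(C)O1)CC(=C)CO[Si](C)(C)C(C)(C)C | intermediate
15 | (3R)-5-{[(tert-butyldimethylsilyl)oxy]methyl}hex-5-en-1-yn-3-ol | C#C[C@H](O)CC(=C)CO[Si](C)(C)C(C)(C)C | intermediate
16 | paraformaldehyde (as formaldehyde) | C=O | starting material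
17 | (4R)-1-(dicyclohexylamino)-6-{[(tert-butyldimethylsilyl)oxy]methyl}hept-6-en-2-yn-4-ol | C1CCC(CC1)N(CC#C[C@H](O)CC(=C)CO[Si](C)(C)C(C)(C)C)C1CCCCC1 | intermediate
18 | (4R)-6-{[(tert-butyldimethylsilyl)oxy]methyl}hepta-1,2,6-trien-4-ol | C=C=C[C@H](O)CC(=C)CO[Si](C)(C)C(C)(C)C | intermediate
19 | (4R)-6-{[(tert-butyldimethylsilyl)oxy]methyl}-4-[(triethylsilyl)oxy]hepta-1,2,6-triene | C=C=C[C@H](O[Si](CC)(CC)CC)CC(=C)CO[Si](C)(C)C(C)(C)C | intermediate
20 | (2Z,4R)-1,2-bis(Bpin)-6-(TBSO-methyl)-4-(TESO)hepta-2,6-diene | CC1(C)OB(C/C(B2OC(C)(C)C(C)(C)O2)=C\[C@H](O[Si](CC)(CC)CC)CC(=C)CO[Si](C)(C)C(C)(C)C)OC1(C)C | intermediate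
21 | O6-Bpin borate of alcohol 22 | C=CCC[C@H](CO[Si](C)(C)C(C)(C)C)C[C@H](OB1OC(C)(C)C(C)(C)O1)[C@H](C(=C)B1OC(C)(C)C(C)(C)O1)[C@H](O[Si](CC)(CC)CC)CC(=C)CO[Si](C)(C)C(C)(C)C | intermediate
22 | open-chain (4S,6S,7S,8R)-alkenylboronate alcohol | C=CCC[C@H](CO[Si](C)(C)C(C)(C)C)C[C@H](O)[C@H](C(=C)B1OC(C)(C)C(C)(C)O1)[C@H](O[Si](CC)(CC)CC)CC(=C)CO[Si](C)(C)C(C)(C)C | intermediate
23 | open-chain (4S,6S,7R,8R)-alkenylboronate mesylate | C=CCC[C@H](CO[Si](C)(C)C(C)(C)C)C[C@H](OS(C)(=O)=O)[C@H](C(=C)B1OC(C)(C)C(C)(C)O1)[C@H](O[Si](CC)(CC)CC)CC(=C)CO[Si](C)(C)C(C)(C)C | intermediate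
24 | carbon dioxide | O=C=O | starting material
25 | potassium (4S,6S,7R,8R)-6-mesyloxy-11(13)-en-12-oate | C=CCC[C@H](CO[Si](C)(C)C(C)(C)C)C[C@H](OS(C)(=O)=O)[C@H](C(=C)C(=O)[O-])[C@H](O[Si](CC)(CC)CC)CC(=C)CO[Si](C)(C)C(C)(C)C.[K+] | intermediate
26 | open-chain (4S,6R,7S,8R)-α-methylene-γ-butyrolactone | C=CCC[C@H](CO[Si](C)(C)C(C)(C)C)C[C@H]1OC(=O)C(=C)[C@@H]1[C@H](O[Si](CC)(CC)CC)CC(=C)CO[Si](C)(C)C(C)(C)C | intermediate
27 | macrocyclic lactone, 8-OTES, 14,15-bis-OTBS | CC[Si](CC)(CC)O[C@@H]1C/C(CO[Si](C)(C)C(C)(C)C)=C\CC[C@H](CO[Si](C)(C)C(C)(C)C)C[C@H]2OC(=O)C(=C)[C@H]12 | intermediate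
28 | macrocyclic lactone, 8-OH, 14,15-bis-OTBS | O[C@@H]1C/C(CO[Si](C)(C)C(C)(C)C)=C\CC[C@H](CO[Si](C)(C)C(C)(C)C)C[C@H]2OC(=O)C(=C)[C@H]12 | intermediate
29 | methacrylic anhydride | C=C(C)C(=O)OC(=O)C(C)=C | starting material
30 | macrocyclic lactone, 8-O-methacrylate, 14,15-bis-OTBS | C=C(C)C(=O)O[C@@H]1C/C(CO[Si](C)(C)C(C)(C)C)=C\CC[C@H](CO[Si](C)(C)C(C)(C)C)C[C@H]2OC(=O)C(=C)[C@H]12 | intermediate
31 | CNP0546547.2 | C=C(C)C(=O)O[C@@H]1C/C(CO)=C\CC[C@H](CO)C[C@H]2OC(=O)C(=C)[C@H]12 | target

Total step count: 18. Longest linear sequence: 13 steps (9 → 31, steps 6–18).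

Steps most likely to fail

Step 14. The mesylate may be lost by base-induced elimination toward C7, or the boronate may be protonated before CO2 is taken up. The fallback sets out from 23 and replaces transmetalation under basic conditions by a base-free reductive carboxylation of an electrophile. Iododeboronation (NaOH, I2, THF, 0 °C) gives the alkenyl iodide F1. Nickel catalysis (NiCl2(PPh3)2, PPh3, Mn powder, Et4NI, DMF, CO2 1 atm, 25 °C, then 60 °C) converts it into the iodomanganese carboxylate F2. This closes onto C6 with the same inversion, and the route is rejoined at 26.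

Step 15. The diene may oligomerise at workable dilution, or the ring may close onto the C13 methylene of the lactone instead of the hindered C10 alkene. The fallback sets out from 23 and moves the metathesis in front of lactone formation, where the only other 1,1-disubstituted alkene is the very hindered alkenylboronate. Ring closure with the same ruthenium catalyst gives the macrocyclic boronate mesylate F3. Under the conditions of step 14 this passes through the macrocyclic potassium carboxylate F4, and the route is rejoined at 27.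

Step 12. Facial selectivity may be poor if the acid catalyst and the C8 stereocentre oppose each other, the diboration may attack the internal allene bond, or allyl transfer from the hindered Z-boronate may be slow. The fallback sets out from 19 and 8 and replaces the allylboronate by a catalytically formed allylcopper species. A three-component borylative coupling (CuCl, (R)-SEGPHOS, NaOtBu cat., B2pin2, THF, rt) generates the 2-boryl allylcopper F5 in the presence of the aldehyde. The ligand on copper then controls both faces. The adduct is borate 21, and hydrolysis rejoins the route at 22.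

Further compounds
F1 | step 14 | alkenyl iodide analogue of 23 (C11–I) | C=CCC[C@H](CO[Si](C)(C)C(C)(C)C)C[C@H](OS(C)(=O)=O)[C@H](C(=C)I)[C@H](O[Si](CC)(CC)CC)CC(=C)CO[Si](C)(C)C(C)(C)C
F2 | step 14 | iodomanganese 6-mesyloxy-11(13)-en-12-oate | C=CCC[C@H](CO[Si](C)(C)C(C)(C)C)C[C@H](OS(C)(=O)=O)[C@H](C(=C)C(=O)[O-])[C@H](O[Si](CC)(CC)CC)CC(=C)CO[Si](C)(C)C(C)(C)C.[Mn+2].[I-]
F3 | step 15 | macrocyclic alkenylboronate mesylate | CC[Si](CC)(CC)O[C@@H]1C/C(CO[Si](C)(C)C(C)(C)C)=C\CC[C@H](CO[Si](C)(C)C(C)(C)C)C[C@H](OS(C)(=O)=O)[C@@H]1C(=C)B2OC(C)(C)C(C)(C)O2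
F4 | step 15 | macrocyclic potassium 6-mesyloxy-11(13)-en-12-oate | CC[Si](CC)(CC)O[C@@H]1C/C(CO[Si](C)(C)C(C)(C)C)=C\CC[C@H](CO[Si](C)(C)C(C)(C)C)C[C@H](OS(C)(=O)=O)[C@@H]1C(=C)C(=O)[O-].[K+]
F5 | step 12 | (Z)-2-boryl allylcopper from 19 (ligand omitted) | [Cu]C/C(B1OC(C)(C)C(C)(C)O1)=C\[C@H](O[Si](CC)(CC)CC)CC(=C)CO[Si](C)(C)C(C)(C)C
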